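Assumption: the target is achiral (no stereocentre), so "single enantiomer" needs no stereocontrol; 3,5-dibromo-2-fluorobenzaldehyde is taken as a catalogue chemical.

**Retrosynthetic overview**
1. The phenol OH comes from an aryl formate, which comes from an aryl aldehyde by Baeyer–Villiger oxidation; the CHO sits exactly where the OH must end up.
2. The diaryl ether C–O bond comes from SNAr of 2,4-dibromophenoxide on 3,5-dibromo-2-fluorobenzaldehyde, where the same CHO activates the C–F bond.
3. No ring is formed: both benzene rings are bought with all four bromines in place, so there is no late bromination and no regiochemistry to control.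

**Route**

Step 1
Reactants: 1 2,4-dibromophenol; 2 3,5-dibromo-2-fluorobenzaldehyde
Product: 3 3,5-dibromo-2-(2,4-dibromophenoxy)benzaldehyde
Conditions: K2CO3 (1.5 equiv), DMAc, 100 °C, N2
Reagents that add atoms: none
Why: Nucleophilic aromatic substitution (SNAr): the fluorine is ortho to CHO (Meisenheimer stabilisation) and further activated inductively by the two Br, while both C–Br bonds are meta to CHO and stay untouched; no stereocentre is involved.

Step 2
Reactants: 3 3,5-dibromo-2-(2,4-dibromophenoxy)benzaldehyde
Product: 5 3,5-dibromo-2-(2,4-dibromophenoxy)phenol, via aryl formate 4 (not isolated)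
Conditions: mCPBA (1.5 equiv), CH2Cl2, rt (reflux if slow); then MeOH, cat. conc. HCl, rt
Reagents that add atoms: mCPBA (3-chloroperoxybenzoic acid), OOC(=O)c1cccc(Cl)c1
Why: Baeyer–Villiger oxidation (Dakin-type): in the Criegee adduct the aryl group bearing the ortho aryloxy donor migrates to oxygen to give the formate, and acid-catalysed methanolysis frees the phenol; aryl bromides and the diaryl ether are inert, and no stereocentre is created.

**Compound list**
1 | 2,4-dibromophenol | Oc1ccc(Br)cc1Br | starting material
2 | 3,5-dibromo-2-fluorobenzaldehyde | O=Cc1cc(Br)cc(Br)c1F | starting material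
3 | 3,5-dibromo-2-(2,4-dibromophenoxy)benzaldehyde | O=Cc1cc(Br)cc(Br)c1Oc1ccc(Br)cc1Br | intermediate
4 | 3,5-dibromo-2-(2,4-dibromophenoxy)phenyl formate | O=COc1cc(Br)cc(Br)c1Oc1ccc(Br)cc1Br | intermediate
5 | 3,5-dibromo-2-(2,4-dibromophenoxy)phenol (achiral) | Oc1cc(Br)cc(Br)c1Oc1ccc(Br)cc1Br | target

**Totals**
Total step count: 2. Longest linear sequence: 2.

**Steps most likely to fail** (the route has only two steps, so both are ranked; there is no third)

Step 2 is the most likely to fail. On this electron-poor ring, hydride migration can compete with aryl migration and give the benzoic acid instead of formate 4. The fallback sets out from 3 and comes back to the route at 5. Compound 3 is treated with MeMgBr (THF, −78 °C) to give racemic 1-[3,5-dibromo-2-(2,4-dibromophenoxy)phenyl]ethan-1-ol F1. Dess–Martin periodinane (CH2Cl2, rt) oxidises it to 1-[3,5-dibromo-2-(2,4-dibromophenoxy)phenyl]ethan-1-one F2, which removes the temporary stereocentre. Baeyer–Villiger oxidation of this methyl ketone (CF3CO3H from TFAA and urea–H2O2, Na2HPO4, CH2Cl2) then has only methyl, the poorest migrating group, competing with aryl. It gives 3,5-dibromo-2-(2,4-dibromophenoxy)phenyl acetate F3, and K2CO3 in MeOH followed by acidic work-up delivers 5.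

Step 1 is the second risk. The C–F bond is flanked by CHO and Br, the dibromophenoxide is a weak nucleophile, and the aldehyde may suffer in hot base. The fallback reverses the polarity of the ether formation; it sets out from 2 and comes back to the route at 3. Compound 2 is hydrolysed (aq. KOH, DMSO, 60 °C, then H3O+) to 3,5-dibromo-2-hydroxybenzaldehyde F4, which is also a catalogue chemical. Separately, 1,3-dibromobenzene is converted with I2, mCPBA and TfOH (CH2Cl2) into bis(2,4-dibromophenyl)iodonium triflate F5; iodination occurs at C4, ortho and para to the two bromines. The potassium phenoxide of F4 (K2CO3, DMF, 60–80 °C) is then O-arylated by F5 in a metal-free ligand coupling at iodine(III) to give 3.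

**Further compounds**
F1 | step 2 | 1-[3,5-dibromo-2-(2,4-dibromophenoxy)phenyl]ethan-1-ol (racemic) | CC(O)c1cc(Br)cc(Br)c1Oc1ccc(Br)cc1Br
F2 | step 2 | 1-[3,5-dibromo-2-(2,4-dibromophenoxy)phenyl]ethan-1-one | CC(=O)c1cc(Br)cc(Br)c1Oc1ccc(Br)cc1Br
F3 | step 2 | 3,5-dibromo-2-(2,4-dibromophenoxy)phenyl acetate | CC(=O)Oc1cc(Br)cc(Br)c1Oc1ccc(Br)cc1Br
F4 | step 1 | 3,5-dibromo-2-hydroxybenzaldehyde | O=Cc1cc(Br)cc(Br)c1O
F5 | step 1 | bis(2,4-dibromophenyl)iodonium trifluoromethanesulfonate | Brc1ccc([I+]c2ccc(Br)cc2Br)c(Br)c1.[O-]S(=O)(=O)C(F)(F)F
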